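Conventions: drimane numbering for the decalin (C1–C10, C11 on C9, C12 the methyl on C8), the oxygen-bearing carbon on C4 is called C18, and β is the face of the C10 methyl. Ring C is primed (C1′ carries C11, C2′ the hydroxyl, C4′ the methyl, C5′ the ketone, C6′ the epoxide CH). Ar = 5-methoxy-2-(methoxymethoxy)-4-methylphenyl.

## The problem

Epoxypholamin B (30; 4R,5R,9S,10R,1′S,2′R,6′S) is a trans-fused drim-7-ene (rings A and B) whose C11 methylene on C9 is bonded to C1′ of ring C, a 1′,6′-epoxy-2′-hydroxy-4′-methylcyclohex-3′-en-5′-one. The decalin has four stereocentres: two quaternary (C4 with β-methyl and α-CH2OH, C10 with β-methyl) and two tertiary (C5 and C9, both α-H). Ring C has three: C1′ and C6′ of the epoxide and the C2′ carbinol, whose hydroxyl is anti to the epoxide oxygen. C11 insulates the two sets, so the decalin cannot be relied on to choose the face of ring C; the epoxide needs reagent control, and it can then direct the C2′ reduction. Within the decalin only C4 has to come from an enantioselective reaction: it is 1,3 to C10 and can bias its formation, and C5 and C9 can afterwards be set by protonation on the face away from the two β-methyl groups. The fragile parts are the epoxy enone with its γ-hydroxyl (base, nucleophiles, strong acid), the C7=C8 alkene (migration, or attack by an ortho phenol, under Lewis acids) and any intermediate with an acyl group on C9 of a drim-7-ene, which can lose its C9 configuration by enolisation. Ring C is therefore unveiled last from an arene, and C9 is fixed under kinetic control. The feature that opens the route is the C18 hydroxyl: it stands three bonds from C6, and closing C18–O–C6 to a five-membered enol ether locks C7=C6–C5=C10 as an s-cis diene whose faces differ essentially by the C4 methyl. That diene can take up C8, C9 and the aryl-bearing C11 as an alkyne and close ring B at the quaternary C10.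

## Retrosynthesis

**Ring C (30 back to 26).** The two C–O bonds of the epoxide, the C2′–H bond and the C5′ carbonyl are taken apart in the order 30 ⇒ 29 ⇒ 28 ⇒ 27 ⇒ 26. Carrying a finished epoxyquinol through C–C bond formation was rejected because of its fragility. Oxidative dearomatisation of the para-methoxyphenol 26 gives the monoketal 27, in which C2′ is a free ketone and C5′ is masked, so the later reduction has only one carbonyl to find. Of the two enone alkenes of 27 only C1′=C6′ has an unsubstituted β-carbon, which fixes the site of nucleophilic epoxidation (28). Three stereocentres and all oxidation of ring C are thereby exchanged for an arene. The forward steps must select the dienone face with a chiral phase-transfer catalyst and deliver hydride to C2′ from the epoxide side (29).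

**Oxygen at C6 and C11 (26 back to 21).** The C6–H and C11–H bonds are traced back to C–O bonds in diol 23 and, before silylation, triol 22 and enone diol 21. These two oxygens are the price of the cycloaddition: the C11 carbonyl activates the alkyne and the C6 oxygen is the enol ether. Both positions are activated (allylic, benzylic), so one radical operation on the bis-xanthate 24 removes both and gives 25; the primary C18 hydroxyl is silylated selectively beforehand. The forward reaction must transfer hydrogen to C6 and not to C8 of the allyl radical, and the phenol must be released (26) without acid-induced cyclisation onto C8.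

**C9 and C5 (21 back to 18).** The C9–H and C5–H bonds and the C6 carbonyl are traced back to the cyclohexa-1,4-diene 18. Simply hydrolysing 18 and equilibrating with base would place C9–H between a ketone and a vinylogous ketone and leave its configuration to thermodynamics. That is unsafe, because 9-acyl drim-7-enes tend to drift to the 9α series under base. Instead, γ-deprotonation of the enone in 18 and kinetic α-protonation of the dienolate from the α face give 19. The C11 ketone is then reduced (20) before the C6 carbonyl exists, and hydrolysis of the 2-alkoxydiene protonates C5 from the α face to give 21. The forward steps must protonate at C9 rather than back at C7, and on the face opposite the C10 methyl.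

**Ring B (18 back to 12 and 17).** C7–C8 and C9–C10 are cut, which divides the skeleton into the bicyclic dienol ether 12 (ring A, C4 to C7, C18) and the aryl butynone 17 (C8, C9, C11, C12 and the arene). Cutting elsewhere in ring B would not make the quaternary C10 while joining two halves of similar size. The reaction asked for is a Diels–Alder addition with "para" regiochemistry and addition anti to the C4 methyl.

**Diene (12 back to 1, 2 and 8).** The C6–O bond is cut (5-exo hydroalkoxylation of the enynol 11, from silyl enyne 10), then C5–C6 (Sonogashira coupling of enol triflate 7 with 8 to give 9), then the C10 methyl (6) and the C4 methyl (5, from enamine 3 of keto ester 1 and auxiliary 2). Direct enantioselective hydroxymethylation of 2,6-dimethylcyclohexanone was set aside: its enol ether is racemic at the second methyl-bearing carbon and a catalyst would have to override that centre. Auxiliary-controlled methylation of an achiral β-keto ester enamine has no such conflict, and the ester serves as the C18 oxygen at the right carbon.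

**Ynone (17 back to 13).** C9–C11 is cut to the aldehyde 15 and a propynyl nucleophile (16 after addition). The two phenol oxygens are told apart at the start by chelation-controlled demethylation of 13 ortho to the formyl group (14), so that C2′ later carries the free phenol and C5′ the methyl ether needed for the monoketal.

## Roads not taken

Alternative 1: The cut is through C4–C5 and C9–C10, so that rings A and B arise together from an acyclic chain. An allylic alcohol whose oxygen is C18 is epoxidised by the Sharpless method (Ti(O-i-Pr)4, a dialkyl tartrate, t-BuOOH), silylated and extended to the epoxy β-keto ester A2. MeAlCl2 then opens the epoxide at C4, the trisubstituted alkene adds, and the keto ester enol closes ring B to give the bicyclic keto ester A1.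
- Merits: one catalytic asymmetric step of known sense fixes the absolute configuration, and the chair–chair transition state delivers C4, C5, C10 and the trans fusion together.
- Weak points: the epoxide must ionise at a tertiary carbon carrying a deactivating CH2OSi group. A1 has a C3 hydroxyl that 30 lacks. The C8 ketone must become the C7=C8 alkene with its methyl. The arene is still missing, so C11 must be reduced, activated and joined to an aryl nucleophile next to C9.
- Comparison: for the stereochemistry of the decalin this road is the safer one, and the chosen plan cannot match its certainty at C5 and C10. The chosen plan sets convergence against it: after step 12 every carbon of 30 is in place, C18 is at the right oxidation level, ring A needs no deoxygenation, and the two superfluous oxygens leave in one operation.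

Alternative 2: The cut is at the two C–O bonds of the epoxide in the silyl-protected quinone monoketal A4. t-BuOOH and a cinchona-derived quaternary ammonium salt add hydroperoxide to C6′ and close the epoxide at C1′ to give A3.
- Merits: catalyst control is placed exactly where substrate control is absent, the step is mild and late, and the dienone offers only one alkene with an unsubstituted β-carbon.
- Weak points: it is an endgame and presupposes the drimenyl arene with its four stereocentres; the reaction class is best documented for dienones without an α-alkyl group.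
- Comparison: as a single step it is better precedented than the cycloaddition, and it does not compete with the chosen plan, which uses the same epoxidation as step 21 on the free C18 alcohol 27 in place of A4. As an organising idea it leaves the skeleton, both quaternary carbons and the ring fusion open, and these decide the length of the synthesis.

Alternative 3: The cut is through C1–C10 and C4–C5: ring B is bought as 2,6-dimethyl-1,4-benzoquinone A6 and ring A comes from (Z)-3-silyloxypenta-1,3-diene A7. A chiral oxazaborolidinium Lewis acid binds one quinone carbonyl and the diene adds to a methyl-bearing alkene, giving the cis-fused ene-dione A5 with C10 set by the catalyst.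
- Merits: catalytic and enantioselective from two simple achiral compounds; ring B arrives with its C8 methyl and the C7=C8 alkene.
- Weak points: C4 is only a methine, so C18 needs a second, diastereoselective alkylation. The C3 oxygen must be removed and the cis fusion epimerised. The C9 carbonyl must become CH–CH2Ar by a C–C bond formation next to a quaternary carbon, and the C6 oxygen must go as well.
- Comparison: for enantiocontrol and for C10 this road is as good as or better than the chosen one, which needs an auxiliary for C4 and relay to C10. The chosen plan offers in return a key-step product that already contains C18, the arene and C11, with two oxygens to delete where this road has three plus two further C–C bonds.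

Key step: step 12

Assumption: L-valine tert-butyl ester in toluene/HMPA is taken to give the (R)-keto ester 5; if the sense is opposite, D-valine tert-butyl ester is used with no other change. The pseudoenantiomer of the phase-transfer catalyst that gives the (1′R,6′S)-epoxide 28 is chosen by trial.

## Steps

Step 1
Reactants: 1 ethyl 2-oxocyclohexane-1-carboxylate; 2 L-valine tert-butyl ester
Product: 3 ethyl 2-{[(2S)-1-tert-butoxy-3-methyl-1-oxobutan-2-yl]amino}cyclohex-1-ene-1-carboxylate
Conditions: BF3·OEt2 (cat.), toluene, reflux, Dean–Stark
Reagents that add atoms: none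
Why: Acid-catalysed condensation of a β-keto ester with a primary amine gives the hydrogen-bonded enamino ester; no stereocentre is formed.

Step 2
Reactants: 3 enamino ester
Product: 5 ethyl (1R)-1-methyl-2-oxocyclohexane-1-carboxylate, via α-methylated ketimine 4 (not isolated)
Conditions: LiN(i-Pr)2, toluene, −78 °C; HMPA (1 equiv); MeI, −78 → −55 °C; then aq. citric acid, rt
Reagents that add atoms: iodomethane (CI); water (O)
Why: Auxiliary-controlled alkylation of a chiral lithio-enamine: lithium is chelated by nitrogen and the valine ester carbonyl, the isopropyl group screens one face, and methylation at carbon sets the quaternary centre that becomes C4. Mild acid hydrolysis of the ketimine releases the ketone and the auxiliary.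

Step 3
Reactants: 5 ethyl (1R)-1-methyl-2-oxocyclohexane-1-carboxylate
Product: 6 ethyl (1R)-1,3-dimethyl-2-oxocyclohexane-1-carboxylate (both C3 epimers)
Conditions: LiN(i-Pr)2, THF, −78 °C; MeI, −78 → 0 °C
Reagents that add atoms: iodomethane (CI)
Why: Enolate alkylation; only C3 can be deprotonated because C1 is quaternary. The C3 configuration is irrelevant, since this carbon becomes sp2 in the next step.

Step 4
Reactants: 6 ethyl (1R)-1,3-dimethyl-2-oxocyclohexane-1-carboxylate
Product: 7 ethyl (1R)-1,3-dimethyl-2-{[(trifluoromethyl)sulfonyl]oxy}cyclohex-2-ene-1-carboxylate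
Conditions: KN(SiMe3)2, THF, −78 °C; PhNTf2, −78 → 0 °C
Reagents that add atoms: N-phenylbis(trifluoromethanesulfonimide) (O=S(=O)(N(c1ccccc1)S(=O)(=O)C(F)(F)F)C(F)(F)F)
Why: O-Triflation of the only possible enolate gives the tetrasubstituted enol triflate, as known for 2,2,6-trisubstituted cyclohexanones.

Step 5
Reactants: 7 enol triflate; 8 ethynyl(trimethyl)silane
Product: 9 ethyl (1R)-1,3-dimethyl-2-[(trimethylsilyl)ethynyl]cyclohex-2-ene-1-carboxylate
Conditions: Pd(PPh3)4 (5 mol %), CuI (10 mol %), Et3N, DMF, 50 °C
Reagents that add atoms: none
Why: Sonogashira coupling of a vinyl triflate with a terminal alkyne forms C5–C6; it is well established for 2,6,6-trisubstituted cyclohexenyl triflates.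

Step 6
Reactants: 9 silyl enyne ester
Product: 10 {(1R)-1,3-dimethyl-2-[(trimethylsilyl)ethynyl]cyclohex-2-en-1-yl}methanol
Conditions: i-Bu2AlH (2.5 equiv), CH2Cl2, −78 → 0 °C
Reagents that add atoms: none
Why: Hydride reduction of the hindered ester to the primary alcohol (C18–OH); the silylated enyne is inert at low temperature.

Step 7
Reactants: 10 silyl enynol
Product: 12 (3aR)-3a,7-dimethyl-1-methylidene-1,3,3a,4,5,6-hexahydro-2-benzofuran (the C18–O–C6 dienol ether), via terminal enynol 11 (not isolated)
Conditions: Bu4NF, THF, 0 → 60 °C; base-washed glassware, product used crude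
Reagents that add atoms: none
Why: Fluoride cleaves the C–Si bond and the resulting ammonium alkoxide adds to the near alkyne carbon in a 5-exo-dig hydroalkoxylation, as in fluoride- or base-promoted cyclisations of 2-ethynylbenzyl alcohols and pent-4-yn-1-ols. The quaternary carbon next to oxygen-bearing C18 blocks aromatisation to a furan.

Step 8
Reactants: 13 2,5-dimethoxy-4-methylbenzaldehyde
Product: 14 2-hydroxy-5-methoxy-4-methylbenzaldehyde
Conditions: BCl3, CH2Cl2, −78 → 0 °C; aq. work-up
Reagents that add atoms: none
Why: Chelation-directed ether cleavage: boron bound to the formyl oxygen removes only the ortho methyl group.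

Step 9
Reactants: 14 2-hydroxy-5-methoxy-4-methylbenzaldehyde
Product: 15 5-methoxy-2-(methoxymethoxy)-4-methylbenzaldehyde
Conditions: MOMCl, i-Pr2NEt, CH2Cl2, 0 °C → rt
Reagents that add atoms: chloromethyl methyl ether (COCCl)
Why: Alkylation of the phenol gives an acetal that survives the Grignard addition, the oxidation, the heat of the cycloaddition, amide bases and hydrides.

Step 10
Reactants: 15 MOM-protected aldehyde
Product: 16 1-[5-methoxy-2-(methoxymethoxy)-4-methylphenyl]but-2-yn-1-ol (racemic)
Conditions: MeC≡CMgBr, THF, −78 → 0 °C
Reagents that add atoms: prop-1-ynylmagnesium bromide (CC#C[Mg]Br)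
Why: Grignard addition to the aldehyde forms C9–C11; the carbinol centre is removed in the next step.

Step 11
Reactants: 16 propargylic alcohol
Product: 17 1-[5-methoxy-2-(methoxymethoxy)-4-methylphenyl]but-2-yn-1-one
Conditions: MnO2, CH2Cl2, rt
Reagents that add atoms: none
Why: Selective oxidation of a benzylic, propargylic alcohol to the ynone under neutral conditions, which avoids isomerisation to the allenyl ketone.

Step 12
Reactants: 12 bicyclic dienol ether; 17 aryl butynone
Product: 18 11-Ar-6,18-epoxydrima-5,8-dien-11-one (4β-methyl, 10β-methyl)
Conditions: toluene (1 M), BHT, 110 °C, sealed base-washed tube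
Reagents that add atoms: none
Why: A concerted but asynchronous normal-demand [4+2] cycloaddition (Diels–Alder) joins the 2-alkoxydiene C7=C6–C5=C10 of 12 to the alkyne of 17, forming C7–C8 and C9–C10. The closest known reactions are the Diels–Alder additions of 1-vinylcyclohexene-type ring A dienes and of 2-oxygenated dienes to acetylenic ketones, aldehydes and esters used for drimanes. Ring B closes by intermolecular six-membered annulation, both new bonds forming in one step on the same face of the diene. The only new stereocentre, quaternary C10, is controlled by C4: the five-membered ring holds C18 near the diene plane, so the pseudo-axial C4 methyl, 1,3 to C10, is the one group over the β face and the alkyne adds to the α face, leaving the C10 methyl syn to the C4 methyl. The "para" regioselectivity that is needed follows from the ring oxygen on C6, which makes C7 the nucleophilic terminus; C7 bonds to the ynone β-carbon C8 and C10 to the acyl-bearing C9. The enol-ether ring also locks the diene s-cis, which is what should make the fully substituted terminus reactive enough, and an alkyne dienophile leaves no endo/exo question. Neutral, base-free conditions avoid ynone-to-allenone isomerisation and hydrolysis of the enol ether.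

Step 13
Reactants: 18 Diels–Alder adduct
Product: 19 11-Ar-6,18-epoxydrima-5,7-dien-11-one (9α-H), used crude
Conditions: KN(SiMe3)2, THF, −78 °C; then AcOH, −78 °C
Reagents that add atoms: none
Why: Deconjugative protonation: the enone is deprotonated at the doubly allylic C7 and the extended enolate is protonated kinetically at its α-carbon C9. The proton arrives anti to the axial C10 methyl, which gives 9α-H and moves the alkene to C7=C8.

Step 14
Reactants: 19 deconjugated ketone
Product: 21 11-Ar-11,18-dihydroxydrim-7-en-6-one (5α-H, 9α-H, C11 epimers), via C11 carbinol dienol ether 20 (not isolated)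
Conditions: i-Bu2AlH, toluene, −78 °C; then 0.5 M aq. HCl, THF, 0 °C
Reagents that add atoms: water (O)
Why: The C11 ketone is reduced first, so C9 never lies between two carbonyl groups. Hydrolysis of the 2-alkoxydiene then protonates C5 on the α face, away from both β-methyls, and gives the trans-fused conjugated enone and the free C18 alcohol.

Step 15
Reactants: 21 enone diol
Product: 22 11-Ar-drim-7-ene-6,11,18-triol (C6 and C11 epimers)
Conditions: NaBH4, CeCl3·7H2O, MeOH, −20 °C
Reagents that add atoms: none
Why: Luche 1,2-reduction of the enone removes the last carbonyl that could epimerise C5 or C9; the new carbinol centre is deleted later.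

Step 16
Reactants: 22 triol
Product: 23 11-Ar-18-(tert-butyldimethylsilyloxy)drim-7-ene-6,11-diol
Conditions: TBSCl, imidazole, DMF, 0 °C → rt
Reagents that add atoms: tert-butyldimethylsilyl chloride (CC(C)(C)[Si](C)(C)Cl)
Why: The primary C18 hydroxyl is silylated far faster than the two hindered secondary alcohols.

Step 17
Reactants: 23 diol
Product: 24 6,11-bis(O-alkyl S-methyl dithiocarbonate) of 23
Conditions: NaH, CS2, imidazole (cat.), THF, 0 °C → rt; then MeI
Reagents that add atoms: carbon disulfide (S=C=S); iodomethane (CI)
Why: Standard xanthate formation from the two alkoxides. An allylic xanthate that has shifted to its S-allyl isomer leads to the same radical in the next step.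

Step 18
Reactants: 24 bis-xanthate
Product: 25 11-Ar-18-(tert-butyldimethylsilyloxy)drim-7-ene
Conditions: Bu3SnH, AIBN (cat.), toluene, 100 °C
Reagents that add atoms: none
Why: Barton–McCombie deoxygenation at both positions. The benzylic C11 radical is reduced directly, and the C6–C7–C8 allyl radical should take hydrogen at its less hindered secondary end C6, keeping the trisubstituted C7=C8 alkene.

Step 19
Reactants: 25 protected drimenyl arene
Product: 26 11-(2-hydroxy-5-methoxy-4-methylphenyl)drim-7-en-18-ol
Conditions: HCl (1.25 M in MeOH), 0 → 40 °C
Reagents that add atoms: none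
Why: Acid methanolysis removes the aryl MOM acetal and the primary silyl ether together. Without a Lewis acid the trisubstituted alkene should be neither protonated nor attacked by the phenol.

Step 20
Reactants: 26 para-methoxyphenol
Product: 27 2-(18-hydroxydrim-7-en-11-yl)-4,4-dimethoxy-5-methylcyclohexa-2,5-dien-1-one
Conditions: PhI(OAc)2, MeOH, 0 °C
Reagents that add atoms: methanol (CO)
Why: Oxidative dearomatisation of a para-methoxyphenol by the trivalent iodine reagent, with methanol captured at the methoxy-bearing carbon, gives the quinone monoketal with C2′ as ketone and C5′ as ketal. A primary alcohol is not oxidised under these conditions.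

Step 21
Reactants: 27 quinone monoketal
Product: 28 (1′R,6′S)-1′,6′-epoxy-1′-(18-hydroxydrim-7-en-11-yl)-5′,5′-dimethoxy-4′-methylcyclohex-3′-en-2′-one
Conditions: t-BuOOH (70% aq.), N-benzylcinchoninium or N-benzylcinchonidinium chloride (10 mol %; pseudoenantiomer chosen for the configuration of 28), aq. NaOH, toluene, 0 °C → rt
Reagents that add atoms: tert-butyl hydroperoxide (CC(C)(C)OO)
Why: Weitz–Scheffer epoxidation under chiral phase-transfer catalysis, a known reaction of quinone monoketals. The hydroperoxide anion adds to C6′, the only unsubstituted β-carbon, and the enolate closes at C1′; the chiral ion pair selects the face, since the decalin is too remote to do so.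

Step 22
Reactants: 28 epoxy ketone ketal
Product: 29 (1′S,2′R,6′S)-1′,6′-epoxy-1′-(18-hydroxydrim-7-en-11-yl)-5′,5′-dimethoxy-4′-methylcyclohex-3′-en-2′-ol
Conditions: i-Bu2AlH (3 equiv), THF, −78 °C
Reagents that add atoms: none
Why: 1,2-Reduction of the only carbonyl. Aluminium bound to the epoxide oxygen should deliver hydride on that face, and the C11 chain, which leans to the other face, reinforces this; the hydroxyl thus ends anti to the epoxide.

Step 23
Reactants: 29 epoxy alcohol ketal
Product: 30 Epoxypholamin B
Conditions: PPTS, acetone/H2O (10:1), rt
Reagents that add atoms: water (O)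
Why: Mild hydrolysis of the dimethyl ketal, driven by conjugation of the new C5′ ketone with C3′=C4′; the epoxide and the allylic alcohol tolerate these conditions.

## Compound list

1 | ethyl 2-oxocyclohexane-1-carboxylate | CCOC(=O)C1CCCCC1=O | starting material
2 | L-valine tert-butyl ester | CC(C)[C@H](N)C(=O)OC(C)(C)C | starting material
3 | ethyl 2-{[(2S)-1-tert-butoxy-3-methyl-1-oxobutan-2-yl]amino}cyclohex-1-ene-1-carboxylate | CCOC(=O)C1=C(N[C@@H](C(C)C)C(=O)OC(C)(C)C)CCCC1 | intermediate
4 | ethyl (1R)-2-{[(2S)-1-tert-butoxy-3-methyl-1-oxobutan-2-yl]imino}-1-methylcyclohexane-1-carboxylate | CCOC(=O)[C@]1(C)CCCCC1=N[C@@H](C(C)C)C(=O)OC(C)(C)C | intermediate (not isolated)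
5 | ethyl (1R)-1-methyl-2-oxocyclohexane-1-carboxylate | CCOC(=O)[C@]1(C)CCCCC1=O | intermediate
6 | ethyl (1R)-1,3-dimethyl-2-oxocyclohexane-1-carboxylate (C3 epimers) | CCOC(=O)[C@]1(C)CCCC(C)C1=O | intermediate
7 | ethyl (1R)-1,3-dimethyl-2-{[(trifluoromethyl)sulfonyl]oxy}cyclohex-2-ene-1-carboxylate | CCOC(=O)[C@]1(C)CCCC(C)=C1OS(=O)(=O)C(F)(F)F | intermediate
8 | ethynyl(trimethyl)silane | C#C[Si](C)(C)C | starting material
9 | ethyl (1R)-1,3-dimethyl-2-[(trimethylsilyl)ethynyl]cyclohex-2-ene-1-carboxylate | CCOC(=O)[C@]1(C)CCCC(C)=C1C#C[Si](C)(C)C | intermediate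
10 | {(1R)-1,3-dimethyl-2-[(trimethylsilyl)ethynyl]cyclohex-2-en-1-yl}methanol | OC[C@]1(C)CCCC(C)=C1C#C[Si](C)(C)C | intermediate
11 | [(1R)-2-ethynyl-1,3-dimethylcyclohex-2-en-1-yl]methanol | OC[C@]1(C)CCCC(C)=C1C#C | intermediate (not isolated)
12 | (3aR)-3a,7-dimethyl-1-methylidene-1,3,3a,4,5,6-hexahydro-2-benzofuran | C=C1OC[C@]2(C)CCCC(C)=C12 | intermediate
13 | 2,5-dimethoxy-4-methylbenzaldehyde | COc1cc(C)c(OC)cc1C=O | starting material
14 | 2-hydroxy-5-methoxy-4-methylbenzaldehyde | COc1cc(C=O)c(O)cc1C | intermediate
15 | 5-methoxy-2-(methoxymethoxy)-4-methylbenzaldehyde | COCOc1cc(C)c(OC)cc1C=O | intermediate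
16 | 1-[5-methoxy-2-(methoxymethoxy)-4-methylphenyl]but-2-yn-1-ol (racemic) | CC#CC(O)c1cc(OC)c(C)cc1OCOC | intermediate
17 | 1-[5-methoxy-2-(methoxymethoxy)-4-methylphenyl]but-2-yn-1-one | CC#CC(=O)c1cc(OC)c(C)cc1OCOC | intermediate
18 | 11-Ar-6,18-epoxydrima-5,8-dien-11-one (4β-Me, 10β-Me) | CC1=C(C(=O)c2cc(OC)c(C)cc2OCOC)[C@@]3(C)CCC[C@@]4(C)COC(C1)=C34 | intermediate
19 | 11-Ar-6,18-epoxydrima-5,7-dien-11-one (9α-H) | O=C(c1cc(OC)c(C)cc1OCOC)[C@H]2C(C)=CC3=C4[C@](C)(CO3)CCC[C@]24C | intermediate
20 | 11-Ar-6,18-epoxydrima-5,7-dien-11-ol (9α-H, C11 epimers) | OC(c1cc(OC)c(C)cc1OCOC)[C@H]2C(C)=CC3=C4[C@](C)(CO3)CCC[C@]24C | intermediate (not isolated)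
21 | 11-Ar-11,18-dihydroxydrim-7-en-6-one (5α-H, 9α-H, C11 epimers) | OC(c1cc(OC)c(C)cc1OCOC)[C@H]2C(C)=CC(=O)[C@H]3[C@](C)(CO)CCC[C@]23C | intermediate
22 | 11-Ar-drim-7-ene-6,11,18-triol (C6 and C11 epimers) | OC(c1cc(OC)c(C)cc1OCOC)[C@H]2C(C)=CC(O)[C@H]3[C@](C)(CO)CCC[C@]23C | intermediate
23 | 11-Ar-18-(tert-butyldimethylsilyloxy)drim-7-ene-6,11-diol | OC(c1cc(OC)c(C)cc1OCOC)[C@H]2C(C)=CC(O)[C@H]3[C@](C)(CO[Si](C)(C)C(C)(C)C)CCC[C@]23C | intermediate
24 | 6,11-bis(O-alkyl S-methyl dithiocarbonate) of 23 | CSC(=S)OC(c1cc(OC)c(C)cc1OCOC)[C@H]2C(C)=CC(OC(=S)SC)[C@H]3[C@](C)(CO[Si](C)(C)C(C)(C)C)CCC[C@]23C | intermediate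
25 | 11-Ar-18-(tert-butyldimethylsilyloxy)drim-7-ene | COCOc1cc(C)c(OC)cc1C[C@H]2C(C)=CC[C@H]3[C@](C)(CO[Si](C)(C)C(C)(C)C)CCC[C@]23C | intermediate
26 | 11-(2-hydroxy-5-methoxy-4-methylphenyl)drim-7-en-18-ol | Cc1cc(O)c(C[C@H]2C(C)=CC[C@H]3[C@](C)(CO)CCC[C@]23C)cc1OC | intermediate
27 | 2-(18-hydroxydrim-7-en-11-yl)-4,4-dimethoxy-5-methylcyclohexa-2,5-dien-1-one | CC1=CC(=O)C(C[C@H]2C(C)=CC[C@H]3[C@](C)(CO)CCC[C@]23C)=CC1(OC)OC | intermediate
28 | (1′R,6′S)-1′,6′-epoxy-1′-(18-hydroxydrim-7-en-11-yl)-5′,5′-dimethoxy-4′-methylcyclohex-3′-en-2′-one | CC1=CC(=O)[C@]2(C[C@H]3C(C)=CC[C@H]4[C@](C)(CO)CCC[C@]34C)O[C@@H]2C1(OC)OC | intermediate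
29 | (1′S,2′R,6′S)-1′,6′-epoxy-1′-(18-hydroxydrim-7-en-11-yl)-5′,5′-dimethoxy-4′-methylcyclohex-3′-en-2′-ol | CC1=C[C@@H](O)[C@]2(C[C@H]3C(C)=CC[C@H]4[C@](C)(CO)CCC[C@]34C)O[C@@H]2C1(OC)OC | intermediate
30 | Epoxypholamin B | CC1=C[C@@H](O)[C@]2(C[C@H]3C(C)=CC[C@H]4[C@](C)(CO)CCC[C@]34C)O[C@@H]2C1=O | target

## Step count and least certain steps

Total: 23 steps. Longest linear sequence: 19 steps (steps 1–7 and 12–23); the ynone branch (steps 8–11) has 4.

**Step 12 (key step).** The cycloaddition at the fully substituted C10 terminus may be slow, so that decomposition of the dienol ether or ynone-to-allenone isomerisation competes; the two diene faces may also be told apart insufficiently. Fallback, from 12 back to 18: the diene 12 is combined with but-2-ynal, a smaller and more electrophilic dienophile (toluene, 60–80 °C), to give the tricyclic aldehyde F1 with the same two bonds formed. 1-Methoxy-4-(methoxymethoxy)-2-methylbenzene F2, made from 4-methoxy-3-methylphenol with MOMCl and i-Pr2NEt, is lithiated ortho to the acetal (n-BuLi, TMEDA, THF, 0 °C) and added to F1 to give the carbinol F3, which MnO2 oxidises to 18. The arene then enters after ring B has closed, at the cost of two steps.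

**Step 13.** The proton may return to C7, the base may remove a proton from the C8 methyl instead, or C9 may be protonated from the β face. Fallback, from 18 back to 21: the C11 ketone is reduced first (i-Bu2AlH, toluene, −78 °C) to the allylic carbinol F3. Buffered hydrolysis of the enol ether (PPTS, wet acetone, 0 °C) gives the β,γ-unsaturated hydroxy ketone F4. DBU then moves the C8=C9 alkene into conjugation with the only carbonyl left, C6, the C9 hydrogen arriving by γ-protonation of the dienolate on the α face; this gives 21.

**Step 18.** Hydrogen transfer to the tertiary C8 end of the allyl radical would move the alkene to C6=C7, and thermal elimination of the xanthates could compete. Fallback, from 23 back to 25: both secondary alcohols are acetylated (Ac2O, DMAP, pyridine) to the diacetate F5, and both C–O bonds are cleaved with Li in NH3/THF at −78 °C without added proton donor. Benzylic and allylic acetates are reduced through carbanions, and the allyl anion is protonated by ammonia at its less substituted end, C6.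

**Step 21.** Face selection may be low, because the ion pair has to distinguish the faces of an α-alkyl dienone with no nearby stereocentre, and the α-substituted enone may react slowly. Fallback, from 26 back to 30, with an auxiliary in place of the catalyst: oxidation of 26 with PhI(OAc)2 in CH2Cl2 in the presence of threo-hydrobenzoin of the handedness that delivers the drawn epoxide, then a trace of acid, gives the spiro-dioxolane dienone F6. Its phenyl groups differentiate the faces of C1′=C6′ in a t-BuOOH/DBU epoxidation to the epoxy ketone F7. i-Bu2AlH gives the anti epoxy alcohol F8, and aqueous trifluoroacetic acid removes the auxiliary to give 30.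

**Step 22.** Hydride may be delivered from the face opposite to the epoxide, giving the syn epoxy alcohol. Fallback, from 28 back to 29: the syn alcohol F9 from that reduction is inverted by a Mitsunobu reaction (4-nitrobenzoic acid, PPh3, diisopropyl azodicarboxylate, THF) to the anti 4-nitrobenzoate F10, and K2CO3 in MeOH releases 29. The neopentyl C18 hydroxyl reacts far more slowly, and any ester formed there is cleaved in the same methanolysis.

## Further compounds

F1 | step 12 | 6,18-epoxydrima-5,8-dien-11-al (4β-Me, 10β-Me) | CC1=C(C=O)[C@@]2(C)CCC[C@@]3(C)COC(C1)=C23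
F2 | step 12 | 1-methoxy-4-(methoxymethoxy)-2-methylbenzene | COCOc1ccc(OC)c(C)c1
F3 | step 12 | 11-Ar-6,18-epoxydrima-5,8-dien-11-ol (C11 epimers) | CC1=C(C(O)c2cc(OC)c(C)cc2OCOC)[C@@]3(C)CCC[C@@]4(C)COC(C1)=C34
F4 | step 13 | 11-Ar-11,18-dihydroxydrim-8-en-6-one (5α-H, C11 epimers) | OC(c1cc(OC)c(C)cc1OCOC)C2=C(C)CC(=O)[C@H]3[C@](C)(CO)CCC[C@]23C
F5 | step 18 | 6,11-diacetate of 23 | CC(=O)OC(c1cc(OC)c(C)cc1OCOC)[C@H]2C(C)=CC(OC(C)=O)[C@H]3[C@](C)(CO[Si](C)(C)C(C)(C)C)CCC[C@]23C
F6 | step 21 | threo-hydrobenzoin ketal analogue of 27 (configuration of the auxiliary not encoded in the SMILES of F6–F8) | CC1=CC(=O)C(C[C@H]3C(C)=CC[C@H]4[C@](C)(CO)CCC[C@]34C)=CC12OC(c5ccccc5)C(c5ccccc5)O2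
F7 | step 21 | threo-hydrobenzoin ketal analogue of 28 | CC1=CC(=O)[C@]3(C[C@H]4C(C)=CC[C@H]5[C@](C)(CO)CCC[C@]45C)O[C@@H]3C12OC(c6ccccc6)C(c6ccccc6)O2
F8 | step 21 | threo-hydrobenzoin ketal analogue of 29 | CC1=C[C@@H](O)[C@]3(C[C@H]4C(C)=CC[C@H]5[C@](C)(CO)CCC[C@]45C)O[C@@H]3C12OC(c6ccccc6)C(c6ccccc6)O2
F9 | step 22 | 2′-epimer of 29 (hydroxyl syn to the epoxide) | CC1=C[C@H](O)[C@]2(C[C@H]3C(C)=CC[C@H]4[C@](C)(CO)CCC[C@]34C)O[C@@H]2C1(OC)OC
F10 | step 22 | 2′-O-(4-nitrobenzoate) of 29 | CC1=C[C@@H](OC(=O)c5ccc(cc5)[N+](=O)[O-])[C@]2(C[C@H]3C(C)=CC[C@H]4[C@](C)(CO)CCC[C@]34C)O[C@@H]2C1(OC)OC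
A1 | alternative 1 | bicyclic keto ester: methyl 3β-hydroxy-8-oxo-18-(tert-butyldimethylsilyloxy)-12-nordriman-11-oate | COC(=O)[C@H]1C(=O)CC[C@H]2[C@](C)(CO[Si](C)(C)C(C)(C)C)[C@@H](O)CC[C@]12C
A2 | alternative 1 | methyl (E)-7-methyl-9-{3-methyl-3-[(tert-butyldimethylsilyloxy)methyl]oxiran-2-yl}-3-oxonon-6-enoate | COC(=O)CC(=O)CC/C=C(\C)CC[C@@H]1O[C@@]1(C)CO[Si](C)(C)C(C)(C)C
A3 | alternative 2 | 18-O-tert-butyldimethylsilyl ether of 28 | CC1=CC(=O)[C@]2(C[C@H]3C(C)=CC[C@H]4[C@](C)(CO[Si](C)(C)C(C)(C)C)CCC[C@]34C)O[C@@H]2C1(OC)OC
A4 | alternative 2 | 18-O-tert-butyldimethylsilyl ether of 27 | CC1=CC(=O)C(C[C@H]2C(C)=CC[C@H]3[C@](C)(CO[Si](C)(C)C(C)(C)C)CCC[C@]23C)=CC1(OC)OC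
A5 | alternative 3 | cis-fused ene-dione adduct with C3 silyl enol ether | C[C@@H]1C(O[Si](C)(C)C(C)(C)C)=CC[C@]2(C)C(=O)C(C)=CC(=O)[C@H]12
A6 | alternative 3 | 2,6-dimethyl-1,4-benzoquinone | CC1=CC(=O)C=C(C)C1=O
A7 | alternative 3 | (Z)-3-(tert-butyldimethylsilyloxy)penta-1,3-diene | C=C/C(O[Si](C)(C)C(C)(C)C)=C/C
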